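(The earlier runs and the new flask were generated by integration from invented constants; the scatter is artificial.)

Follow one molecule of starting material through the flask and ask its chances at the fork: catalyst intermediate A carries it on towards target, and protic impurity turns it into quenched substrate. I reckoned the target at the end as those chances times the starting material gone by then.

| flask | starting material | reagent | protic impurity | free catalyst | temperature | remark | time |
|---|---|---|---|---|---|---|---|
| delta | 0.012 M | 0.0054 M | 0.012 M | 1.2 mM | 2 °C | run made earlier |  |
| theta | 0.012 M | 0.0081 M | 0.012 M | 1.2 mM | 19 °C | run made earlier |  |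
| Friday's | 0.012 M | 0.0108 M | 0.0120 M | 1.2 mM | 10 °C |  | 50 h |
| Monday's | 0.012 M | 0.0108 M | 0.0120 M | 1.2 mM |  | at −5 °C until 40 h, from then on at 25 °C | 50 h |
| Sunday's | 0.012 M | 0.0108 M | 0.0120 M | 1.2 mM | 25 °C |  | 50 h |
| Thursday's | 0.012 M | 0.0108 M | 0.0120 M | 1.2 mM | −5 °C |  | 50 h |

| run | time / h | target / % | starting material / % |
|---|---|---|---|
| delta | 8.00 | 1.2 | 95.8 |
| delta | 15.0 | 0 | 91.1 |
| delta | 25.0 | 1.5 | 84.7 |
| delta | 30.0 | 0.4 | 82.4 |
| delta | 40.0 | 3.2 | 77.9 |
| delta | 48.0 | 6.3 | 74.2 |
| delta | 60.0 | 6.4 | 69.2 |
| theta | 5.00 | 4.4 | 85.3 |
| theta | 10.0 | 10.2 | 74.6 |
| theta | 15.0 | 15.9 | 64.2 |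
| theta | 20.0 | 22.0 | 52.8 |
| theta | 25.0 | 27.2 | 48.0 |
| theta | 30.0 | 31.8 | 40.8 |
| theta | 40.0 | 39.5 | 28.6 |

(standard deviation of a reading: 1 percentage point)

- which flask leads in amount of target, in percent of the starting material charged ("all alike" within 1.5 percentage points) (Friday's / Monday's / Sunday's / Thursday's / all alike)
- how much target is there at the end, in percent of the starting material charged: Friday's
- how much target is there at the end, in percent of the starting material charged: Monday's
- how much target is there at the end, in percent of the starting material charged: Sunday's
- how much target is there at the end, in percent of the starting material charged: Thursday's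

- steps thought possible: reagent + free catalyst -> catalyst intermediate A; starting material + catalyst intermediate A -> catalyst intermediate B; catalyst intermediate B -> released group + catalyst intermediate C; catalyst intermediate C -> free catalyst + target; target -> over-reaction product; starting material + protic impurity -> quenched substrate

Starting material can sit on the catalyst as catalyst intermediate B, up to 10.0% of its charge, so I left out the opening hours of the theta run. From 10.0 h to 40.0 h the theta run gained 29 percentage points of target and lost 46 points of starting material. So I read 63.7% for what I called the fork share, the target gained per starting material lost after the opening hours. It is a reading and carries the scatter.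

Then I turned the settings one after the other. Temperature came first. By hand I expected warmth to favour target, and the delta run against the theta run, which differ in reagent too, pointed that way. At 40.0 h the delta run held 3.2% of target and the theta run ten times as much, 39.5%, while the starting material left stood at 77.9% in the delta run and 28.6% in the theta run. The delta run's own share, from 8.00 h to 60.0 h, read 19.5%.

Reagent came second. One reagent is spent per target along the steps thought possible, and Sunday's charge covers 90.0% of the starting material, above the fork share, so I did not expect reagent to be the limiting reagent there.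

Time came last. The theta run's fall, taken as first order, gave 0.0313 h⁻¹, which over 50 h leaves 20.9%. Sunday's is warmer than the theta run, so I expected less left and my reckoning for it ran up towards 63.7% of the charge. The other flasks stand below 25 °C for 40 h or longer, so I put Sunday's first.

The forecast also chose Sunday's, with 52% for Sunday's (range 38% to 66%), 24% for Monday's, 18% for Friday's and 2.2% for Thursday's. For Sunday's it reckoned “less some over-reaction (suggested by theta's slowing)”, and my reckoning stood above its figure.

The flasks gave 64.7% for Sunday's, 26.6% for Monday's, 22.4% for Friday's and 1.59% for Thursday's, so Sunday's led, and Sunday's stood 13 points above the forecast.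

    reagent + free catalyst → catalyst intermediate A (k = 0.0190 M⁻¹ s⁻¹, Ea = 68.0 kJ mol⁻¹)
    starting material + catalyst intermediate A → catalyst intermediate B (k = 0.0260 M⁻¹ s⁻¹, Ea = 52.0 kJ mol⁻¹)
    catalyst intermediate B → released group + catalyst intermediate C (k = 2.80 × 10⁻⁴ s⁻¹, Ea = 102 kJ mol⁻¹)
    catalyst intermediate C → free catalyst + target (k = 0.0230 s⁻¹, Ea = 77.0 kJ mol⁻¹)
    target → over-reaction product (k = 3.70 × 10⁻⁸ s⁻¹, Ea = 116 kJ mol⁻¹)
    starting material + protic impurity → quenched substrate (k = 5.60 × 10⁻⁴ M⁻¹ s⁻¹, Ea = 50.0 kJ mol⁻¹)
    (constants at 25 °C)

Sunday's had lost 97.2% of its starting material by 50.0 h, and that loss times the fork share gives 61.9%, a little below the 64.7% of target it held. Over-reaction product stood at 0.284% in Sunday's. The neighbour is Monday's flask read at 4.0 d instead of 50 h. Its starting material was down to 1.08%, so the same reckoning gave 63.0%, and that reading held 64.2% of target.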